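(Readings and results are calculated from invented constants; the scatter is artificial.)

The theta run, with 0.26 equiv of X, read 1.00 % of Z, the mean of its readings at 4.00 min and 6.00 min. The delta run, with ten times the X, read 27.3 % at 6.00 min.

common to all: J 5.0 × 10⁻⁴ M

|  | X | Q | remark | time |
|---|---|---|---|---|
| theta | 0.26 equiv | 1 equiv | run made earlier |  |
| delta | 2.6 equiv | 1 equiv | run made earlier |  |
| oak | 0.500 equiv | 1.00 equiv |  | 6.0 min |
| birch | 1.20 equiv | 1.00 equiv |  | 6.0 min |
| larch | 4.00 equiv | 1.00 equiv |  | 6.0 min |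

| run | time / min | Z / % | E / % | J / % |
|---|---|---|---|---|
| theta | 0.500 | 1.2 | 1.5 | 31.2 |
| theta | 0.833 | 0.8 | 1.0 | 25.0 |
| theta | 1.33 | 1.1 | 0.9 | 23.7 |
| theta | 2.00 | 1.1 | 0 | 21.9 |
| theta | 4.00 | 0.8 | 1.0 | 19.5 |
| theta | 6.00 | 1.2 | 0 | 18.7 |
| delta | 1.00 | 33.1 | 1.8 | 7.1 |
| delta | 2.00 | 33.4 | 3.0 | 5.9 |
| delta | 3.00 | 31.8 | 3.5 | 5.6 |
| delta | 4.00 | 30.8 | 2.8 | 4.2 |
| delta | 5.00 | 29.8 | 2.2 | 4.9 |
| delta | 6.00 | 27.3 | 3.3 | 5.0 |

(scatter of a reading: 0.5 percentage points)

- the analysis behind the earlier runs scatters by 0.5 percentage points, standard deviation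

1. final Z, as a percentage of the J charged, for each flask in turn (oak, birch, larch)

Two chemists dispute the new flasks. The first says that Z holds two exchanged ligands, so it needs two X and should climb faster than the X charged. From these readings she gets 1.44 for the slope, the apparent order in X: the logarithm of the ratio of Z over the logarithm of the ratio of X, at equal J and Q. It stands above one. Scaling delta by that power gives, in my own reckoning, 2.56 % for oak, 8.99 % for birch and 50.7 % for larch.

The second chemist distrusts theta, whose Z of 1.00 % is read with a scatter of 0.5 percentage points. He takes delta alone and keeps Z proportional to X, a slope of one. That gives 5.25 %, 12.6 % and 42.0 %. She answers that his line puts theta at 2.73 %.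

Her forecast is 2.5 %, 10 % and 42 %. At larch it stands lower than my reckoning, trimmed “because of the sink and the slow decline of Z seen in delta”.

The flasks give 2.05 %, 9.97 % and 43.3 %, and the forecast lies within the margin.

    J + E → L (k = 390 M⁻¹ s⁻¹)
    J ⇌ G (K = 2.30, k = 0.0510 s⁻¹)
    E + X ⇌ Q + Z (K = 10.0, k = 150 M⁻¹ s⁻¹)
    J + X ⇌ Q + E (K = 0.720, k = 78.0 M⁻¹ s⁻¹)

The proportional view misses oak, 5.25 % against 2.05 %, but at larch it gives 42.0 % against 43.3 %, and the slope reckoned again from delta to larch is 1.07. From oak to birch the slope is steeper, 1.81. In oak at 0.0608 min, a molecule of J went to G 3.0 times as fast as it took up X, counting the forward rate of each step alone. Between those two forward steps, its chance of taking X was 25.3 %.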